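**Retrosynthetic overview**

1. Feature: ring B (the dihydrofuran) holds O1, C2 (isopropenyl) and C3 (benzylic acyloxy) in a row, with the two substituents trans. This O1–C2–C3(O) array is what remains when one allylic carbon is inserted between the phenoxide oxygen and the formyl carbon of a salicylaldehyde.
2. First disconnection: the C3–O ester and the side-chain acetate, giving the trans-(2R,3S) 3-ol and a silyl-protected (Z)-2-(hydroxymethyl)but-2-enoic acid (from crotonaldehyde through its Z α-iodide and carbonylation).
3. Key disconnection: C2–C3 and O1–C2, giving 5-acetylsalicylaldehyde and a chiral S-methallyl sulfonium salt of isothiocineole; this is a sulfur ylide (4+1) annulation through a transient trans vinyl oxirane.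
4. Ring order: the benzene ring is bought; ring B is the only ring made and is closed in the key step.

Key step: step 4

Assumption on the chemistry: the exo S-methallyl ylide of isothiocineole is taken to select faces as the S-benzyl ylide does (alkenyl group syn to the sulfur lone pair, attack on the lobe away from the gem-dimethyl carbon); on that model the (1S,4S,5S) sulfide from (S)-limonene leads to the (2S,3S) epoxide and hence the (2R,3S) alcohol, so the route is written with that enantiomer.

**Route**

Step 1
Reactants: 1 4'-hydroxyacetophenone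
Product: 2 5-acetylsalicylaldehyde (5-acetyl-2-hydroxybenzaldehyde)
Conditions: MgCl2, Et3N, (CH2O)n, MeCN, reflux; then 1 M HCl
Reagents that add atoms: paraformaldehyde (source of formaldehyde), C=O
Why: Magnesium-mediated ortho-formylation (Casnati–Skattebøl reaction), in which the magnesium phenoxide delivers formaldehyde to the carbon ortho to oxygen, a second formaldehyde oxidises the benzylic alkoxide to the aldehyde, and the para position is blocked by the acetyl group.

Step 2
Reactants: 3 (S)-(−)-limonene
Product: 4 (1S,4S,5S)-isothiocineole [(1S,4S,5S)-4,7,7-trimethyl-6-thiabicyclo[3.2.1]octane]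
Conditions: S8, γ-terpinene, neat, 110–125 °C; fractional distillation
Reagents that add atoms: sulfur, S1SSSSSSS1
Why: Known radical thiolation–cyclisation of limonene with elemental sulfur, with γ-terpinene as hydrogen-atom donor; the limonene stereocentre becomes C1, the sulfur bridge can span C7 and C5 only on one face, and the C4 methyl group ends anti to that bridge as in the known sulfide.

Step 3
Reactants: 4 (1S,4S,5S)-isothiocineole; 5 methallyl bromide (3-bromo-2-methylprop-1-ene)
Product: 6 (1S,4S,5S)-4,7,7-trimethyl-6-(2-methylallyl)-6-thiabicyclo[3.2.1]octan-6-ium triflate (S-substituent exo)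
Conditions: LiOSO2CF3, CH2Cl2/H2O, rt; recrystallisation
Reagents that add atoms: lithium trifluoromethanesulfonate, [Li+].[O-]S(=O)(=O)C(F)(F)F
Why: SN2 S-alkylation by the allylic bromide should occur on the exposed exo lone pair of sulfur (the endo one faces the C2–C3–C4 bridge) to give one sulfonium diastereomer, and exchange of bromide for triflate stops dealkylation while recrystallisation can raise the optical purity.

Step 4
Reactants: 2 5-acetylsalicylaldehyde; 6 the S-methallyl sulfonium triflate
Product: 10 trans-(2R,3S)-5-acetyl-2-(prop-1-en-2-yl)-2,3-dihydrobenzofuran-3-ol, via sulfonium ylide 7 (not isolated), via anti betaine 8 (not isolated), via trans vinyl epoxide 9 (not isolated)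
Conditions: Cs2CO3 (2.5 equiv), MeCN, 0 °C to rt; aq. NH4Cl
Reagents that add atoms: none
Why: Proposed new method: carbonate forms the phenoxide of 2 and ylide 7, whose carbon adds to the formyl carbon (new C2–C3 bond) to give anti betaine 8; its alkoxide expels sulfide 4 by 3-exo-tet displacement to give trans vinyl epoxide 9, which the neighbouring phenoxide opens at the allylic carbon with inversion (new O1–C2 bond). The closest known reactions are the isothiocineole-mediated sulfur ylide epoxidation of aryl aldehydes with allylic sulfonium salts and the Corey–Chaykovsky conversion of salicylaldehydes into 2,3-dihydrobenzofuran-3-ols; only their union with a chiral allylic ylide on a free phenoxide is untested. Ring B closes by a 5-endo-tet epoxide opening, which the allylic π system at C2 assists and which has no rival because attack at the benzylic carbon would give an oxetane. The sulfide controls both the ylide face (C2) and, through anti addition, the aldehyde face (C3), so the (2S,3S) epoxide should form and its invertive opening at C2 gives the trans (2R,3S) alcohol. The step needs aldehyde-over-ketone and carbon-over-oxygen selectivity: the formyl group is far more electrophilic than the aryl methyl ketone, the sulfonium α-CH2 is far more acidic than the acetyl CH3, and the acetyl group para to O1 both keeps the phenoxide-bearing aldehyde electrophilic and damps quinone-methide opening of the benzylic C–O bond.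

Step 5
Reactants: 11 (E)-crotonaldehyde
Product: 12 (Z)-2-iodobut-2-enal
Conditions: I2, K2CO3, DMAP (cat.), THF/H2O 1:1, rt
Reagents that add atoms: iodine, II
Why: α-Iodination of an enal by a Baylis–Hillman-type sequence (conjugate addition of DMAP, iodination of the enolate, elimination of DMAP), which returns the more stable alkene with CHO trans to CH3, that is the Z iodide.

Step 6
Reactants: 12 (Z)-2-iodobut-2-enal
Product: 13 (Z)-2-iodobut-2-en-1-ol
Conditions: NaBH4, THF/H2O 9:1, 0 °C
Reagents that add atoms: none
Why: Chemoselective 1,2-reduction of the aldehyde by borohydride, which leaves the α-iodo alkene and its geometry untouched.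

Step 7
Reactants: 13 (Z)-2-iodobut-2-en-1-ol
Product: 14 (Z)-tert-butyl[(2-iodobut-2-en-1-yl)oxy]dimethylsilane
Conditions: TBSCl, imidazole, CH2Cl2, 0 °C to rt
Reagents that add atoms: tert-butyldimethylsilyl chloride, CC(C)(C)[Si](C)(C)Cl
Why: Standard silylation of a primary alcohol, which masks the hydroxyl group for the carbonylation and acylation steps without offering an allylic leaving group.

Step 8
Reactants: 14 the Z vinyl iodide silyl ether
Product: 15 (Z)-2-[(tert-butyldimethylsilyloxy)methyl]but-2-enoic acid
Conditions: Pd(OAc)2 (5 mol %), PPh3 (10 mol %), CO (1 atm), K2CO3, DMF/H2O, 50 °C; work-up at pH 4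
Reagents that add atoms: carbon monoxide, [C-]#[O+]; water, O
Why: Palladium-catalysed hydroxycarbonylation, in which the C–I bond adds to zerovalent palladium with retention, CO inserts and the acylpalladium is hydrolysed, so the carboxyl group takes the place of iodine cis to CH3 (Z acid).

Step 9
Reactants: 15 the Z acid; 10 the trans-(2R,3S) alcohol
Product: 17 (2R,3S)-5-acetyl-2-(prop-1-en-2-yl)-2,3-dihydrobenzofuran-3-yl (Z)-2-[(tert-butyldimethylsilyloxy)methyl]but-2-enoate, via mixed anhydride 16 (not isolated)
Conditions: 2,4,6-Cl3C6H2COCl, Et3N, toluene, rt; then 10, toluene, 60–70 °C (no DMAP)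
Reagents that add atoms: none
Why: Yamaguchi esterification, in which the alcohol attacks the unhindered enoyl carbonyl of the mixed anhydride rather than the di-ortho-substituted aroyl one; the acyl–oxygen bond formation leaves C3 untouched, and omitting a nucleophilic catalyst avoids Z-to-E isomerisation by conjugate addition–elimination.

Step 10
Reactants: 17 the silyl-protected ester
Product: 18 (2R,3S)-5-acetyl-2-(prop-1-en-2-yl)-2,3-dihydrobenzofuran-3-yl (Z)-2-(hydroxymethyl)but-2-enoate
Conditions: HF·pyridine, pyridine, THF, 0 °C to rt
Reagents that add atoms: none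
Why: Fluoride cleavage of the primary silyl ether under buffered, non-basic conditions, which should spare the benzylic ester, the ketone and the alkene geometry.

Step 11
Reactants: 18 the hydroxy ester
Product: 19 (2R,3S)-5-acetyl-2-(prop-1-en-2-yl)-2,3-dihydrobenzofuran-3-yl (Z)-2-(acetoxymethyl)but-2-enoate (target)
Conditions: Ac2O, pyridine, CH2Cl2, 0 °C to rt
Reagents that add atoms: acetic anhydride, CC(=O)OC(C)=O
Why: Acetylation of the primary allylic alcohol with anhydride and pyridine; without DMAP the new allylic acetate should not suffer SN2′ scrambling to the E isomer.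

**Compound list**

1 | 4'-hydroxyacetophenone | CC(=O)c1ccc(O)cc1 | starting material
2 | 5-acetylsalicylaldehyde | CC(=O)c1ccc(O)c(C=O)c1 | intermediate
3 | (S)-(−)-limonene | CC1=CC[C@H](CC1)C(C)=C | starting material
4 | (1S,4S,5S)-isothiocineole | C[C@H]1CC[C@H]2C[C@@H]1SC2(C)C | intermediate
5 | methallyl bromide | C=C(C)CBr | starting material
6 | (1S,4S,5S)-4,7,7-trimethyl-6-(2-methylallyl)-6-thiabicyclo[3.2.1]octan-6-ium triflate, S-alkyl group exo (on the thiolane face away from the C2–C3–C4 bridge) | C[C@H]1CC[C@H]2C[C@@H]1[S@+](CC(C)=C)C2(C)C.[O-]S(=O)(=O)C(F)(F)F | intermediate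
7 | sulfonium 2-methylallylide of 6 | C[C@H]1CC[C@H]2C[C@@H]1[S@+]([CH-]C(C)=C)C2(C)C | intermediate
8 | anti betaine, cesium 4-acetyl-2-[(1S,2R)-3-methyl-1-oxido-2-(isothiocineol-6-ium-6-yl)but-3-enyl]phenoxide | CC(=O)c1ccc([O-])c(c1)[C@H]([O-])[C@@H](C(C)=C)[S@+]2[C@H]3C[C@H](CC[C@@H]3C)C2(C)C.[Cs+] | intermediate
9 | cesium 4-acetyl-2-[(2S,3S)-3-(prop-1-en-2-yl)oxiran-2-yl]phenoxide (trans vinyl epoxide) | CC(=O)c1ccc([O-])c(c1)[C@@H]1O[C@H]1C(C)=C.[Cs+] | intermediate
10 | trans-(2R,3S)-5-acetyl-2-(prop-1-en-2-yl)-2,3-dihydrobenzofuran-3-ol | C=C(C)[C@H]1Oc2ccc(C(C)=O)cc2[C@@H]1O | intermediate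
11 | (E)-crotonaldehyde | C/C=C/C=O | starting material
12 | (Z)-2-iodobut-2-enal | C/C=C(\I)C=O | intermediate
13 | (Z)-2-iodobut-2-en-1-ol | C/C=C(\I)CO | intermediate
14 | (Z)-tert-butyl[(2-iodobut-2-en-1-yl)oxy]dimethylsilane | C/C=C(\I)CO[Si](C)(C)C(C)(C)C | intermediate
15 | (Z)-2-[(tert-butyldimethylsilyloxy)methyl]but-2-enoic acid | C/C=C(\C(=O)O)CO[Si](C)(C)C(C)(C)C | intermediate
16 | (Z)-2-[(tert-butyldimethylsilyloxy)methyl]but-2-enoic 2,4,6-trichlorobenzoic anhydride | C/C=C(\C(=O)OC(=O)c1c(Cl)cc(Cl)cc1Cl)CO[Si](C)(C)C(C)(C)C | intermediate
17 | (2R,3S)-5-acetyl-2-(prop-1-en-2-yl)-2,3-dihydrobenzofuran-3-yl (Z)-2-[(tert-butyldimethylsilyloxy)methyl]but-2-enoate | C=C(C)[C@H]1Oc2ccc(C(C)=O)cc2[C@@H]1OC(=O)/C(=C\C)CO[Si](C)(C)C(C)(C)C | intermediate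
18 | (2R,3S)-5-acetyl-2-(prop-1-en-2-yl)-2,3-dihydrobenzofuran-3-yl (Z)-2-(hydroxymethyl)but-2-enoate | C=C(C)[C@H]1Oc2ccc(C(C)=O)cc2[C@@H]1OC(=O)/C(=C\C)CO | intermediate
19 | (2R,3S)-5-acetyl-2-(prop-1-en-2-yl)-2,3-dihydrobenzofuran-3-yl (Z)-2-(acetoxymethyl)but-2-enoate | C=C(C)[C@H]1Oc2ccc(C(C)=O)cc2[C@@H]1OC(=O)/C(=C\C)COC(C)=O | target

**Step count**

Total: 11 steps. Longest linear sequence: 7 steps (steps 5 to 11, crotonaldehyde to target); the core arm from limonene is 6 steps (2, 3, 4, 9, 10, 11).

**Steps most likely to fail**

1. Step 4 (the proposed new method). The ylide carbon may add too slowly to the formyl group deactivated by the ortho phenoxide, so that the methallyl group is transferred from sulfur to the phenoxide oxygen instead. The phenoxide may displace the sulfide directly in the betaine, which would give the cis isomer. The allylic ylide may also select faces weakly or in the opposite sense. The fallback uses known chemistry, sets out from 2 and returns at 10. Compound 2 would be silylated (i-Pr3SiCl, imidazole, DMF) to 5-acetyl-2-(triisopropylsilyloxy)benzaldehyde F1. Horner–Wadsworth–Emmons olefination of the formyl group with lithiated diethyl (2-methylallyl)phosphonate (n-BuLi, THF, −78 °C) should give 1-{3-[(E)-3-methylbuta-1,3-dienyl]-4-(triisopropylsilyloxy)phenyl}ethanone F2. Shi epoxidation of its trans-disubstituted double bond would use the enantiomer of the D-fructose-derived ketone (KHSO5 as 2KHSO5·KHSO4·K2SO4, K2CO3, MeCN/dimethoxymethane/H2O, 0 °C), chosen because the D-fructose ketone gives (R,R) epoxides from trans-disubstituted styrenes. It should give 1-{3-[(2S,3S)-3-(prop-1-en-2-yl)oxiran-2-yl]-4-(triisopropylsilyloxy)phenyl}ethanone F3. Bu4NF in THF at 0 °C would then free the phenoxide, which opens the epoxide at the allylic carbon to give 10.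

2. Step 9. The activated Z acyl group may isomerise to the more stable E form, the hindered benzylic alcohol may acylate slowly, and prolonged heating may cause ionisation at C3 and elimination toward the benzofuran. The fallback sets out from 10 and 14 and returns at 17. It forms the ester by palladium-catalysed alkoxycarbonylation: vinyl iodide 14, alcohol 10, Pd(OAc)2, Xantphos, CO (1 atm), Et3N, toluene, 60 °C. The acylpalladium formed with retention of alkene geometry is intercepted by the alcohol, so no activated free acid or nucleophilic catalyst is involved.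

3. Step 8. The alkene geometry may be lost through reversible hydropalladation, the silyl ether may be cleaved in warm aqueous carbonate, and CO insertion at the α-branched vinylpalladium may be slow. The fallback sets out from 14 and returns at 15. It replaces catalytic carbonylation by iodine–lithium exchange and carboxylation: t-BuLi (2.1 equiv), Et2O, −78 °C, then dry CO2 and work-up at pH 4. The alkenyllithium holds its configuration at −78 °C and is quenched cold to forestall oxygen-to-carbon silyl migration.

**Further compounds**

F1 | step 4 | 5-acetyl-2-(triisopropylsilyloxy)benzaldehyde | CC(=O)c1ccc(O[Si](C(C)C)(C(C)C)C(C)C)c(C=O)c1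
F2 | step 4 | 1-{3-[(E)-3-methylbuta-1,3-dienyl]-4-(triisopropylsilyloxy)phenyl}ethanone | CC(=O)c1ccc(O[Si](C(C)C)(C(C)C)C(C)C)c(/C=C/C(C)=C)c1
F3 | step 4 | 1-{3-[(2S,3S)-3-(prop-1-en-2-yl)oxiran-2-yl]-4-(triisopropylsilyloxy)phenyl}ethanone | CC(=O)c1ccc(O[Si](C(C)C)(C(C)C)C(C)C)c(c1)[C@@H]1O[C@H]1C(C)=C
F0 | step 9 | none | none
F0 | step 8 | none | none
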